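**Route outline**

- Retrosynthesis: the benzene ring is opened at C8a–C8, C7–C6 and C6–C5 (carbene + alkyne + CO). Then follow C4a=C5 (aldol condensation), O1–C8a (alkynol cycloisomerisation) and C4–C4a (acetylide alkylation), back to geranylgeraniol.
- Enabling feature: ring C4a–C5–C6–C7–C8–C8a is a hydroquinone with unlike oxygens. O1 on C8a is locked in the pyran ring O1–C2–C3–C4–C4a–C8a and the C6 hydroxyl is free. This is the pattern obtained when C8a is an alkoxycarbene carbon, C6–O a CO ligand and the pyran the carbene's own ring.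
- Forward order: the C20 chain (carrying C2, C3, C4) comes first and is extended by two carbons (C4a, C8a). The pyran ring is closed as a 2-oxacyclohexylidene chromium complex, C5 with the masked formyl carbon is attached, the benzene ring is annulated last, and the arene is then unmasked.
- Stereochemistry: C2, the only stereocentre, is set by Sharpless epoxidation of geranylgeraniol (D-(−)-diethyl tartrate, (2R,3R)-epoxide) and its C–O bond is never broken. The E-alkenes of the chain are bought.

Key step: step 10

Remark: commercial dimethoxyacetaldehyde is an aqueous solution; it is taken to be dehydrated (extraction, drying, distillation) immediately before step 8.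

**Route**

Step 1
Reactants: 1 (2E,6E,10E)-geranylgeraniol
Product: 2 (2R,3R)-2,3-epoxygeranylgeraniol
Conditions: Ti(OiPr)4 (10 mol%), D-(−)-diethyl tartrate (12 mol%), t-BuOOH, 4 Å molecular sieves, CH2Cl2, −20 °C
Reagents that add atoms: tert-butyl hydroperoxide CC(C)(C)OO
Why: Sharpless asymmetric epoxidation acts only on the allylic alcohol and leaves the three isolated trisubstituted alkenes alone; the D-(−)-tartrate ligand directs oxygen to the face that gives the (2R,3R)-epoxide (reagent control), which fixes the quaternary carbon C3 that becomes C2 of the chroman.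

Step 2
Reactants: 2 (2R,3R)-2,3-epoxygeranylgeraniol
Product: 3 (3R,6E,10E)-3,7,11,15-tetramethylhexadeca-6,10,14-triene-1,3-diol
Conditions: NaAlH2(OCH2CH2OMe)2, THF, 0 °C → rt; aq. NaOH work-up
Reagents that add atoms: none
Why: Hydroxyl-directed reductive opening of a 2,3-epoxy alcohol by the alkoxyaluminate delivers hydride intramolecularly to C2, the more so as C3 is fully substituted, giving the 1,3-diol without touching the C3–O bond of the stereocentre.

Step 3
Reactants: 3 (3R,6E,10E)-3,7,11,15-tetramethylhexadeca-6,10,14-triene-1,3-diol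
Product: 4 (3R,6E,10E)-3-hydroxy-3,7,11,15-tetramethylhexadeca-6,10,14-trien-1-yl 4-methylbenzenesulfonate
Conditions: TsCl, Et3N, DMAP (cat.), CH2Cl2, 0 °C
Reagents that add atoms: p-toluenesulfonyl chloride Cc1ccc(cc1)S(=O)(=O)Cl
Why: Selective sulfonylation of the primary hydroxyl beside an unreactive tertiary one (standard tosylation); the amine base is too weak to close the oxetane.

Step 4
Reactants: 4 (3R,6E,10E)-3-hydroxy-3,7,11,15-tetramethylhexadeca-6,10,14-trien-1-yl 4-methylbenzenesulfonate
Product: 5 (3R,6E,10E)-3,7,11,15-tetramethyl-3-(triethylsilyloxy)hexadeca-6,10,14-trien-1-yl 4-methylbenzenesulfonate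
Conditions: Et3SiOTf, 2,6-lutidine, CH2Cl2, −78 → 0 °C
Reagents that add atoms: triethylsilyl trifluoromethanesulfonate CC[Si](CC)(CC)OS(=O)(=O)C(F)(F)F
Why: Silyl triflate and a hindered pyridine base silylate a tertiary alcohol reliably (silyl ether protection), so that no alkoxide can form and close the oxetane by 4-exo-tet attack under the strongly basic conditions of step 5.

Step 5
Reactants: 5 (3R,6E,10E)-3,7,11,15-tetramethyl-3-(triethylsilyloxy)hexadeca-6,10,14-trien-1-yl 4-methylbenzenesulfonate; 6 ethynyltrimethylsilane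
Product: 8 triethyl{[(5R,8E,12E)-5,9,13,17-tetramethyl-1-(trimethylsilyl)octadeca-8,12,16-trien-1-yn-5-yl]oxy}silane, via lithium (trimethylsilyl)acetylide 7 (not isolated)
Conditions: 6, n-BuLi, THF, −78 °C; then 5, DMPU, −78 °C → rt
Reagents that add atoms: none
Why: SN2 alkylation of a lithium acetylide by an unhindered primary tosylate in a dipolar cosolvent forms the C4–C4a bond; the C-silyl group keeps the acetylide monofunctional and the quaternary centre is two atoms away from the reacting carbon.

Step 6
Reactants: 8 triethyl{[(5R,8E,12E)-5,9,13,17-tetramethyl-1-(trimethylsilyl)octadeca-8,12,16-trien-1-yn-5-yl]oxy}silane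
Product: 9 (5R,8E,12E)-5,9,13,17-tetramethyloctadeca-8,12,16-trien-1-yn-5-ol
Conditions: Bu4NF, THF, 0 °C → rt
Reagents that add atoms: none
Why: Fluoride-mediated desilylation cleaves the alkynyl C–Si bond and the tertiary O–Si bond in one operation, the alkenes and the terminal alkyne being inert to it.

Step 7
Reactants: 9 (5R,8E,12E)-5,9,13,17-tetramethyloctadeca-8,12,16-trien-1-yn-5-ol; 10 Cr(CO)6
Product: 12 pentacarbonyl{(6S)-6-methyl-6-[(3E,7E)-4,8,12-trimethyltrideca-3,7,11-trien-1-yl]oxan-2-ylidene}chromium, via pentacarbonyl(tetrahydrofuran)chromium 11 (not isolated)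
Conditions: Cr(CO)6, hν (Hg lamp), THF, rt, argon purge; then 9, THF, rt, dark
Reagents that add atoms: none
Why: Photolytic loss of one CO gives the labile THF complex, which binds the terminal alkyne; a 1,2-hydrogen shift gives the chromium vinylidene and the tertiary hydroxyl adds to its electrophilic α-carbon, closing the O1–C8a bond (known cycloisomerisation of ω-alkynols to cyclic Fischer oxacarbene complexes, six-ring closure being helped by the gem-dialkyl effect of the carbinol carbon), while the stereocentre reacts only through its oxygen.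

Step 8
Reactants: 12 pentacarbonyl{(6S)-6-methyl-6-[(3E,7E)-4,8,12-trimethyltrideca-3,7,11-trien-1-yl]oxan-2-ylidene}chromium; 13 dimethoxyacetaldehyde
Product: 15 pentacarbonyl{(6R)-3-(1-hydroxy-2,2-dimethoxyethyl)-6-methyl-6-[(3E,7E)-4,8,12-trimethyltrideca-3,7,11-trien-1-yl]oxan-2-ylidene}chromium (mixture at the two new centres), via lithiated carbene complex 14 (not isolated)
Conditions: n-BuLi, THF, −78 °C; then 13 (anhydrous), −78 °C; AcOH quench at −78 °C
Reagents that add atoms: none
Why: The α-methylene group of an alkoxycarbene complex is strongly acidic, so n-BuLi gives the enolate-like anion, which should add to this non-enolisable, strongly electrophilic α,α-dialkoxy aldehyde (aldol reaction of a Fischer carbene anion); the two new stereocentres form as a mixture and both disappear in step 9.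

Step 9
Reactants: 15 pentacarbonyl{(6R)-3-(1-hydroxy-2,2-dimethoxyethyl)-6-methyl-6-[(3E,7E)-4,8,12-trimethyltrideca-3,7,11-trien-1-yl]oxan-2-ylidene}chromium
Product: 17 pentacarbonyl{(3E,6R)-3-(2,2-dimethoxyethylidene)-6-methyl-6-[(3E,7E)-4,8,12-trimethyltrideca-3,7,11-trien-1-yl]oxan-2-ylidene}chromium, via secondary methanesulfonate 16 (not isolated)
Conditions: MsCl, Et3N, CH2Cl2, 0 °C → rt
Reagents that add atoms: none
Why: Mesylation followed by E1cB elimination through the acidic α-hydrogen (the standard dehydration of carbene aldol adducts) should give the conjugated alkylidene complex as the E isomer, in which the acetal-bearing substituent points away from the bulky Cr(CO)5 group and the C5 hydrogen toward the carbene carbon.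

Step 10
Reactants: 17 pentacarbonyl{(3E,6R)-3-(2,2-dimethoxyethylidene)-6-methyl-6-[(3E,7E)-4,8,12-trimethyltrideca-3,7,11-trien-1-yl]oxan-2-ylidene}chromium; 18 1-(trimethylsilyl)propyne
Product: 20 (2R)-5-(dimethoxymethyl)-2,8-dimethyl-7-(trimethylsilyl)-2-[(3E,7E)-4,8,12-trimethyltrideca-3,7,11-trien-1-yl]-3,4-dihydro-2H-chromen-6-ol, via tricarbonylchromium arene complex 19 (not isolated)
Conditions: 18 (3 equiv), THF (0.05 M), 50 °C, argon, dark; then air, Et2O, rt
Reagents that add atoms: none
Why: Loss of a cis CO ligand lets the alkyne bind and insert into the Cr=C8a bond to give a vinylcarbene, CO insertion turns this into a chromium-bound dienylketene, 6π-electrocyclisation joins the ketene carbon C6 to C5, and a hydrogen shift from C5 to oxygen aromatises the ring to the C6 phenol, held first as its Cr(CO)3 complex 19 and then freed by air. The closest known reaction type is the Dötz benzannulation of alkenyl(alkoxy)carbene chromium complexes with alkynes, in particular of exo-alkylidene 2-oxacycloalkylidene complexes, which give fused hydroquinone monoethers. The only ring closed is the benzene ring (C4a, C5, C6, C7, C8, C8a), by 6π-electrocyclisation of the dienylketene in a formal [3+2+1] assembly on the C4a–C8a edge of the pyran ring already in place, so that the chroman results. No stereocentre is formed and no bond to C2 is made or broken. The step needs regioselective alkyne insertion, which the size difference between Me3Si and methyl should secure by placing silicon next to the CO-derived C6 (at C7) and methyl next to the carbene carbon (at C8); it also needs alkene and carbene carbon held s-cis, which the ring and the E geometry provide, while the unactivated trisubstituted chain alkenes and the acetal should not engage the carbene.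

Step 11
Reactants: 20 (2R)-5-(dimethoxymethyl)-2,8-dimethyl-7-(trimethylsilyl)-2-[(3E,7E)-4,8,12-trimethyltrideca-3,7,11-trien-1-yl]-3,4-dihydro-2H-chromen-6-ol
Product: 22 (2R)-6-hydroxy-2,8-dimethyl-2-[(3E,7E)-4,8,12-trimethyltrideca-3,7,11-trien-1-yl]-3,4-dihydro-2H-chromene-5-carbaldehyde, via 7-silyl aldehyde 21 (not isolated)
Conditions: CF3CO2H, CH2Cl2/H2O, 0 °C, short reaction time; NaHCO3 quench
Reagents that add atoms: water O
Why: Aqueous acid hydrolyses the very labile o-hydroxybenzaldehyde dimethyl acetal, and ipso-protonation at C7 (ortho to the free hydroxyl, para to the C4a alkyl group, giving a β-silyl-stabilised arenium ion) then removes silicon (electrophilic protodesilylation of an arylsilane), the reaction being kept cold, dilute and brief to spare the chain alkenes.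

**Compound list**

1 | (2E,6E,10E)-geranylgeraniol | CC(C)=CCC/C(C)=C/CC/C(C)=C/CC/C(C)=C/CO | starting material
2 | [(2R,3R)-3-methyl-3-[(3E,7E)-4,8,12-trimethyltrideca-3,7,11-trien-1-yl]oxiran-2-yl]methanol | CC(C)=CCC/C(C)=C/CC/C(C)=C/CC[C@@]1(C)O[C@@H]1CO | intermediate
3 | (3R,6E,10E)-3,7,11,15-tetramethylhexadeca-6,10,14-triene-1,3-diol | CC(C)=CCC/C(C)=C/CC/C(C)=C/CC[C@](O)(C)CCO | intermediate
4 | (3R,6E,10E)-3-hydroxy-3,7,11,15-tetramethylhexadeca-6,10,14-trien-1-yl 4-methylbenzenesulfonate | CC(C)=CCC/C(C)=C/CC/C(C)=C/CC[C@](O)(C)CCOS(=O)(=O)c1ccc(C)cc1 | intermediate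
5 | (3R,6E,10E)-3,7,11,15-tetramethyl-3-(triethylsilyloxy)hexadeca-6,10,14-trien-1-yl 4-methylbenzenesulfonate | CC(C)=CCC/C(C)=C/CC/C(C)=C/CC[C@](O[Si](CC)(CC)CC)(C)CCOS(=O)(=O)c1ccc(C)cc1 | intermediate
6 | ethynyltrimethylsilane | C#C[Si](C)(C)C | starting material
7 | lithium (trimethylsilyl)acetylide | [Li]C#C[Si](C)(C)C | intermediate
8 | triethyl{[(5R,8E,12E)-5,9,13,17-tetramethyl-1-(trimethylsilyl)octadeca-8,12,16-trien-1-yn-5-yl]oxy}silane | CC(C)=CCC/C(C)=C/CC/C(C)=C/CC[C@](O[Si](CC)(CC)CC)(C)CCC#C[Si](C)(C)C | intermediate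
9 | (5R,8E,12E)-5,9,13,17-tetramethyloctadeca-8,12,16-trien-1-yn-5-ol | CC(C)=CCC/C(C)=C/CC/C(C)=C/CC[C@](O)(C)CCC#C | intermediate
10 | hexacarbonylchromium, Cr(CO)6 | O=C=[Cr](=C=O)(=C=O)(=C=O)(=C=O)=C=O | starting material
11 | pentacarbonyl(tetrahydrofuran)chromium, Cr(CO)5(THF) | O=C=[Cr-](=C=O)(=C=O)(=C=O)(=C=O)[O+]1CCCC1 | intermediate
12 | pentacarbonyl{(6S)-6-methyl-6-[(3E,7E)-4,8,12-trimethyltrideca-3,7,11-trien-1-yl]oxan-2-ylidene}chromium (same spatial arrangement as in 9; the label is S only because the chain now outranks the ring methylene) | CC(C)=CCC/C(C)=C/CC/C(C)=C/CC[C@]1(C)CCCC(=[Cr](=C=O)(=C=O)(=C=O)(=C=O)=C=O)O1 | intermediate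
13 | dimethoxyacetaldehyde | COC(OC)C=O | starting material
14 | lithium salt of the C3 carbanion of 12 (lithiated carbene complex) | [Li+].CC(C)=CCC/C(C)=C/CC/C(C)=C/CC[C@]1(C)CC[CH-]C(=[Cr](=C=O)(=C=O)(=C=O)(=C=O)=C=O)O1 | intermediate
15 | pentacarbonyl{(6R)-3-(1-hydroxy-2,2-dimethoxyethyl)-6-methyl-6-[(3E,7E)-4,8,12-trimethyltrideca-3,7,11-trien-1-yl]oxan-2-ylidene}chromium, mixture at ring C3 and the carbinol carbon | CC(C)=CCC/C(C)=C/CC/C(C)=C/CC[C@]1(C)CCC(C(O)C(OC)OC)C(=[Cr](=C=O)(=C=O)(=C=O)(=C=O)=C=O)O1 | intermediate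
16 | pentacarbonyl{(6R)-3-[2,2-dimethoxy-1-(methylsulfonyloxy)ethyl]-6-methyl-6-[(3E,7E)-4,8,12-trimethyltrideca-3,7,11-trien-1-yl]oxan-2-ylidene}chromium, same mixture | CC(C)=CCC/C(C)=C/CC/C(C)=C/CC[C@]1(C)CCC(C(OS(C)(=O)=O)C(OC)OC)C(=[Cr](=C=O)(=C=O)(=C=O)(=C=O)=C=O)O1 | intermediate
17 | pentacarbonyl{(3E,6R)-3-(2,2-dimethoxyethylidene)-6-methyl-6-[(3E,7E)-4,8,12-trimethyltrideca-3,7,11-trien-1-yl]oxan-2-ylidene}chromium | CC(C)=CCC/C(C)=C/CC/C(C)=C/CC[C@]1(C)CC/C(=C\C(OC)OC)C(=[Cr](=C=O)(=C=O)(=C=O)(=C=O)=C=O)O1 | intermediate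
18 | 1-(trimethylsilyl)propyne | CC#C[Si](C)(C)C | starting material
19 | tricarbonyl(η6-arene)chromium complex of 20 (the η6 bond of the benzene ring to Cr(CO)3 is written as a dot) | CC(C)=CCC/C(C)=C/CC/C(C)=C/CC[C@]1(C)CCc2c(C(OC)OC)c(O)c([Si](C)(C)C)c(C)c2O1.O=C=[Cr](=C=O)=C=O | intermediate
20 | (2R)-5-(dimethoxymethyl)-2,8-dimethyl-7-(trimethylsilyl)-2-[(3E,7E)-4,8,12-trimethyltrideca-3,7,11-trien-1-yl]-3,4-dihydro-2H-chromen-6-ol | CC(C)=CCC/C(C)=C/CC/C(C)=C/CC[C@]1(C)CCc2c(C(OC)OC)c(O)c([Si](C)(C)C)c(C)c2O1 | intermediate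
21 | (2R)-6-hydroxy-2,8-dimethyl-7-(trimethylsilyl)-2-[(3E,7E)-4,8,12-trimethyltrideca-3,7,11-trien-1-yl]-3,4-dihydro-2H-chromene-5-carbaldehyde | CC(C)=CCC/C(C)=C/CC/C(C)=C/CC[C@]1(C)CCc2c(C=O)c(O)c([Si](C)(C)C)c(C)c2O1 | intermediate
22 | (2R)-6-hydroxy-2,8-dimethyl-2-[(3E,7E)-4,8,12-trimethyltrideca-3,7,11-trien-1-yl]-3,4-dihydro-2H-chromene-5-carbaldehyde, (R)-5-formyl-δ-tocotrienol | CC(C)=CCC/C(C)=C/CC/C(C)=C/CC[C@]1(C)CCc2c(C=O)c(O)cc(C)c2O1 | target

**Step count**

Total steps: 11. Longest linear sequence: 11 steps (1 to 22).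

**Steps most likely to fail**

Step 10. The hindered internal silylalkyne must insert, and the 6π closure must occur at an alkylidene terminus that carries the acetal. Either may be slower than thermal loss of the carbene ligand, or the vinylcarbene and dienylketene may be diverted to cyclobutenone, furan or products without CO insertion. The fallback sets out from 12 and brings the formyl carbon in after the arene is made. Deprotonation with n-BuLi and aminomethylation with dimethyl(methylidene)ammonium iodide should give the Mannich base F1. F1 loses dimethylamine on silica (or after N-methylation with MeI and mild base) to give the exo-methylene complex F2, the unhindered substrate type on which this benzannulation is best precedented. Benzannulation of F2 with 18 under the conditions of step 10 should give 7-silyl-δ-tocotrienol F3. Magnesium-mediated ortho-formylation (MgCl2, Et3N, paraformaldehyde, THF, reflux) can only go to C5, because C7 is blocked by silicon. It should give aldehyde 21, where the route is rejoined and the acid of step 11 completes the synthesis. This detour also removes the aldol pair, steps 8 and 9.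

Step 11. Protonation of the trisubstituted chain alkenes may compete with ipso-protonation of the arene, leading to cation–olefin cyclisation or trifluoroacetate addition in the side chain. The fallback sets out from 17 and avoids silicon and strong acid. Benzannulation with the commercially obtainable 4,4,5,5-tetramethyl-2-(prop-1-yn-1-yl)-1,3,2-dioxaborolane should give the 7-boryl chromanol F4. Alkynylboronic esters are established partners in this reaction and, by the same steric rule, should place boron at C7. Base-mediated protodeboronation of this electron-rich, doubly ortho-substituted arylboronate (K2CO3, MeOH/H2O, 60 °C, argon) should give the 7-unsubstituted acetal F5. Dilute aqueous acetic acid in THF, which leaves the alkenes alone, then hydrolyses the acetal, and the route is rejoined at 22.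

Step 7. Chromium is less efficient for six- than for five-membered oxacarbenes. The vinylidene may form slowly and the alkyne oligomerise, or closure by the hindered tertiary hydroxyl may lag. The fallback sets out from 9 and brings the carbene carbon in as a lactone carbonyl. Anti-Markovnikov hydration of the terminal alkyne (excess dicyclohexylborane, then NaBO3) gives the hydroxy aldehyde, which closes to the lactol F6. Oxidation (TEMPO cat., PhI(OAc)2, CH2Cl2) gives the δ-lactone F7. Addition of dipotassium pentacarbonylchromate F8, K2Cr(CO)5, made from Cr(CO)6 and KC8 in THF at −78 °C, to the lactone carbonyl, followed by Me3SiCl to remove the former carbonyl oxygen, should give 12. This is the known lactone-to-oxacycloalkylidene conversion, and the route is rejoined at 12.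

**Further compounds**

F1 | step 10 | pentacarbonyl{(6R)-3-[(dimethylamino)methyl]-6-methyl-6-[(3E,7E)-4,8,12-trimethyltrideca-3,7,11-trien-1-yl]oxan-2-ylidene}chromium (epimers at C3) | CC(C)=CCC/C(C)=C/CC/C(C)=C/CC[C@]1(C)CCC(CN(C)C)C(=[Cr](=C=O)(=C=O)(=C=O)(=C=O)=C=O)O1
F2 | step 10 | pentacarbonyl{(6R)-6-methyl-3-methylidene-6-[(3E,7E)-4,8,12-trimethyltrideca-3,7,11-trien-1-yl]oxan-2-ylidene}chromium | CC(C)=CCC/C(C)=C/CC/C(C)=C/CC[C@]1(C)CCC(=C)C(=[Cr](=C=O)(=C=O)(=C=O)(=C=O)=C=O)O1
F3 | step 10 | (2R)-2,8-dimethyl-7-(trimethylsilyl)-2-[(3E,7E)-4,8,12-trimethyltrideca-3,7,11-trien-1-yl]-3,4-dihydro-2H-chromen-6-ol | CC(C)=CCC/C(C)=C/CC/C(C)=C/CC[C@]1(C)CCc2cc(O)c([Si](C)(C)C)c(C)c2O1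
F4 | step 11 | (2R)-5-(dimethoxymethyl)-2,8-dimethyl-7-(4,4,5,5-tetramethyl-1,3,2-dioxaborolan-2-yl)-2-[(3E,7E)-4,8,12-trimethyltrideca-3,7,11-trien-1-yl]-3,4-dihydro-2H-chromen-6-ol | CC(C)=CCC/C(C)=C/CC/C(C)=C/CC[C@]1(C)CCc2c(C(OC)OC)c(O)c(B3OC(C)(C)C(C)(C)O3)c(C)c2O1
F5 | step 11 | (2R)-5-(dimethoxymethyl)-2,8-dimethyl-2-[(3E,7E)-4,8,12-trimethyltrideca-3,7,11-trien-1-yl]-3,4-dihydro-2H-chromen-6-ol | CC(C)=CCC/C(C)=C/CC/C(C)=C/CC[C@]1(C)CCc2c(C(OC)OC)c(O)cc(C)c2O1
F6 | step 7 | (6S)-6-methyl-6-[(3E,7E)-4,8,12-trimethyltrideca-3,7,11-trien-1-yl]oxan-2-ol (anomers) | CC(C)=CCC/C(C)=C/CC/C(C)=C/CC[C@]1(C)CCCC(O)O1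
F7 | step 7 | (6S)-6-methyl-6-[(3E,7E)-4,8,12-trimethyltrideca-3,7,11-trien-1-yl]oxan-2-one | CC(C)=CCC/C(C)=C/CC/C(C)=C/CC[C@]1(C)CCCC(=O)O1
F8 | step 7 | dipotassium pentacarbonylchromate, K2Cr(CO)5 | [K+].[K+].O=C=[Cr-2](=C=O)(=C=O)(=C=O)=C=O
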